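(The readings come from a simulation on assumed constants; noise was put on by code.)

Take one natural-log unit of conversion as your measure, as on a semilogarithmic first-order plot: the turnover count is ln of charged over present [starting material], so counts add up, and a minute's count is that minute's mean rate.

the same everywhere: starting material 0.043 M
- Tuesday's: partner 2 equiv; second reagent 0.64 equiv; third reagent 3 equiv; run made earlier
- Saturday's: partner 2 equiv; second reagent 1.6 equiv; third reagent 3 equiv; run made earlier
- Friday's: partner 2 equiv; second reagent 3.3 equiv; third reagent 3 equiv; run made earlier
- ochre: partner 2.00 equiv; second reagent 0.900 equiv; third reagent 3.00 equiv; time 2.0 min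
- violet: partner 2.00 equiv; second reagent 1.80 equiv; third reagent 3.00 equiv; time 2.0 min
- grey: partner 2.00 equiv; second reagent 3.60 equiv; third reagent 3.00 equiv; time 2.0 min

| run | time / s | intermediate A / % | starting material / % | side product / % | target / % | intermediate B / % |
|---|---|---|---|---|---|---|
| Tuesday's | 10.0 | 8.0 | 89.9 | 2.2 | 0.2 | 0 |
| Tuesday's | 15.0 | 12.4 | 85.5 | 2.9 | 0.2 | 0 |
| Tuesday's | 30.0 | 20.8 | 74.3 | 4.9 | 0.4 | 0 |
| Tuesday's | 40.0 | 26.0 | 66.8 | 6.4 | 0.3 | 0.5 |
| Tuesday's | 60.0 | 34.9 | 56.6 | 8.8 | 0 | 0.1 |
| Saturday's | 10.0 | 7.7 | 87.4 | 4.5 | 0 | 0.3 |
| Saturday's | 15.0 | 11.0 | 82.8 | 6.7 | 0.4 | 0.2 |
| Saturday's | 30.0 | 20.4 | 67.7 | 12.5 | 0 | 0.5 |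
| Saturday's | 60.0 | 31.7 | 47.0 | 19.2 | 0 | 1.3 |
| Friday's | 10.0 | 8.3 | 82.4 | 9.6 | 0 | 0.3 |
| Friday's | 15.0 | 10.8 | 75.1 | 13.8 | 0 | 0.1 |
| Friday's | 30.0 | 18.2 | 57.7 | 23.5 | 0.1 | 0.6 |
| Friday's | 40.0 | 21.9 | 48.7 | 28.7 | 0 | 1.3 |
| Friday's | 60.0 | 26.4 | 34.3 | 36.0 | 0 | 2.6 |

(each reading ± 0.3 percentage points)

- which of these there is most of at the end, counted by the starting material in it, ochre (side product / intermediate A / intermediate B / starting material)
- which of these there is most of at the end, counted by the starting material in it, violet (side product / intermediate A / intermediate B / starting material)
- which of these there is most of at the end, counted by the starting material in it, grey (side product / intermediate A / intermediate B / starting material)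
- amount of the one of these that there is most of at the end, in percent of the starting material charged, ochre
- amount of the one of these that there is most of at the end, in percent of the starting material charged, violet
- amount of the one of these that there is most of at the end, in percent of the starting material charged, grey

- the numbers in the tables scatter by 0.3 percentage points (one standard deviation)
- a reading or a percentage of target counts all its forms, free or not

Tuesday's run counts 0.569 in its first minute and Friday's 1.07. A straight line in second reagent then gives first-minute counts of 0.618 for ochre, 0.788 for violet and 1.13 for grey.

Starting material leaves by two exits: to side product, or to the branch of intermediate A and intermediate B. Define the exit constant, a selectivity factor, as side product over branch, divided by the charge ratio of second reagent to partner. I take the branch exit as proportional to [partner], which these runs cannot test, since their partner charge stays at 2 equiv. Friday's run gives 0.752, Saturday's 0.727 and Tuesday's 0.786. So the split of side product to branch is 0.339 in ochre, 0.677 in violet and 1.35 in grey.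

The fall of [starting material] is already inside the log count, so the slowing comes from the two reagents. After its minute, Friday's readings, taken one to one, put partner at 85.5% of charge and second reagent at 88.3%. I let the first minute run near the midpoint between charge and these levels, and the second near these levels, in each flask. That slows the second minute by factors of 0.922 and 0.938, so I multiply each first-minute count by 1.93.

My reckoning leaves starting material at 30.3%, side product at 17.6% and branch at 52.0% in ochre. In violet these are 21.9%, 31.5% and 46.6%. In grey they are 11.4%, 51.0% and 37.6%. The branch holds more than either other in ochre and violet, while side product holds more than either other in grey. Friday's last readings divide the branch into 26.4% intermediate A and 2.6% intermediate B, so I name intermediate A for the branch.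

The forecast gives intermediate A at 48.5% in ochre, intermediate A at 41% in violet and side product at 51% in grey: “A leads in ochre and violet; side product leads in grey.” The flasks give intermediate A at 49.2%, intermediate A at 42.1% and side product at 51.2%.

    starting material + partner → intermediate A (k = 0.100 /M/s)
    crystals ⇌ target, rate k2*(cs2 - [target]) while solid is left; crystals form when [target] > cs2 (solubility = 0.930 mM, k = 1.30 /s)
    starting material + second reagent → side product (k = 0.0750 /M/s)
    second reagent + target ⇌ idle adduct, settled at all times (K = 71.0 /M)
    third reagent + intermediate B → target (k = 0.0420 /M/s)
    second reagent + intermediate A → intermediate B (k = 0.0170 /M/s)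

At 2.00 min in grey, the side-product step uses starting material 1.4 times as fast as the step to intermediate A, beside the split of 1.35 reckoned from the charges. In grey, side product stands higher than intermediate A, 51.2% against 30.8%. Now take the flask like grey with 14.0 equiv of second reagent: the exit constant gives a split of 5.27, so 84.1% of what reacts goes to side product. Computed, that flask ends with 83.9% side product, 6.10% intermediate A and 0.23% starting material.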